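**Retrosynthetic overview**

- Target: (2S)-6-geranyl-5,7,3',5'-tetrahydroxyflavanone. The last operations are global MOM removal and, before it, an enantioselective oxa-Michael closure of ring C from a 2'-hydroxychalcone whose only free phenol is the oxygen para to the geranyl group (the future O1).
- The chalcone comes from Claisen–Schmidt condensation of 3,5-bis(MOM-oxy)benzaldehyde with the ring-A acetophenone, which is made from the geranyl phenol by desilylation, ortho-iodination and Stille acetylation.
- The strategy rests on the E-trisubstituted C2''=C3'' alkene of the geranyl chain and on the benzylic C1'' attached to ring-A C6 between O5 and O7. The C3''–CH3 and C1''–C2'' bonds are made in one pot from 6-methylhept-5-en-1-yne (Zr-catalysed syn-methylalumination) and a 2,6-bis(MOM-oxy)-4-(TIPS-oxy)benzyl chloride (Ni(0) coupling).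
- The benzyl chloride comes from resorcinol: bis-MOM ether, C–H borylation/oxidation at C5, TIPS ether, directed metalation/formylation between the two MOM ethers with reduction, then chlorination.
- Ring order: rings A and B are bought as arenes; ring C (the pyranone) is the only ring formed, and it is formed last, by 6-endo oxa-Michael addition.

Key step: step 7

Assumption: the quinidine-derived thiourea is taken as the pseudoenantiomer that closes the ring to the 2S product; if a test cyclisation shows the opposite sense, the quinine-derived catalyst is used and nothing else changes.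

**Route**

Step 1
Reactants: 1 resorcinol
Product: 2 1,3-bis(methoxymethoxy)benzene
Conditions: MOMCl (2.5 eq), i-Pr2NEt (3 eq), CH2Cl2, 0 °C → rt
Reagents that add atoms: chloromethyl methyl ether, COCCl
Why: O-alkylation of both phenols (MOM protection) with the amine taking up HCl; the acetals serve later as ortho-directing groups and as the final acid-labile protection.

Step 2
Reactants: 2 1,3-bis(methoxymethoxy)benzene
Product: 4 3,5-bis(methoxymethoxy)phenol, via aryl pinacol boronate 3 (not isolated)
Conditions: HBpin (1.5 eq), [Ir(OMe)(cod)]2 (1.5 mol %), dtbpy (3 mol %), THF, 60 °C; then 30 % H2O2, aq NaOH, 0 °C → rt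
Reagents that add atoms: hydrogen peroxide, OO
Why: Iridium-catalysed C–H borylation is sterically governed and should go at C5, the only position not ortho to an oxygen substituent, and oxidation of the boronate in the same pot (borylation/oxidation) gives the phenol with the third oxygen differentiated.

Step 3
Reactants: 4 3,5-bis(methoxymethoxy)phenol
Product: 5 [3,5-bis(methoxymethoxy)phenoxy]tri(propan-2-yl)silane
Conditions: TIPSCl (1.1 eq), imidazole (2 eq), DMF, rt
Reagents that add atoms: chlorotri(propan-2-yl)silane, CC(C)[Si](Cl)(C(C)C)C(C)C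
Why: Standard silylation of a phenol; the bulky TIPS ether marks the oxygen that becomes O1 and shields its two ortho positions from metalation.

Step 4
Reactants: 5 [3,5-bis(methoxymethoxy)phenoxy]tri(propan-2-yl)silane
Product: 8 [2,6-bis(methoxymethoxy)-4-(triisopropylsilyloxy)phenyl]methanol, via aryllithium 6 (not isolated), via aldehyde 7 (not isolated)
Conditions: n-BuLi (1.2 eq), THF, 0 °C; DMF (2 eq), 0 °C → rt; then EtOH, NaBH4, −10 → 0 °C
Reagents that add atoms: N,N-dimethylformamide, CN(C)C=O
Why: Directed ortho-metalation removes the proton between the two MOM ethers (doubly chelation-activated, and remote from the TIPS group), so formylation with DMF puts the future C1'' on the symmetry axis of the arene, and borohydride reduction in the same pot gives the benzylic alcohol.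

Step 5
Reactants: 8 [2,6-bis(methoxymethoxy)-4-(triisopropylsilyloxy)phenyl]methanol
Product: 10 2-(chloromethyl)-1,3-bis(methoxymethoxy)-5-(triisopropylsilyloxy)benzene, via benzylic mesylate 9 (not isolated)
Conditions: MsCl (1.2 eq), LiCl (3 eq), 2,4,6-collidine (2 eq), DMF, 0 °C; cold NaHCO3 work-up, used crude at once
Reagents that add atoms: lithium chloride, [Li+].[Cl-]
Why: Collington–Meyers chlorination through the mesylate runs under buffered, non-acidic conditions, so the MOM and TIPS ethers should survive and the electron-rich chloride is taken on without storage.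

Step 6
Reactants: 11 5-bromo-2-methylpent-2-ene
Product: 12 6-methylhept-5-en-1-yne
Conditions: lithium acetylide–ethylenediamine complex (1.3 eq), DMSO, 5 °C → rt; distillation
Reagents that add atoms: lithium acetylide–ethylenediamine complex, [Li+].[C-]#C.NCCN
Why: SN2 alkylation of lithium acetylide by a primary homoallylic bromide in DMSO gives the terminal enyne and leaves the trisubstituted alkene untouched.

Step 7
Reactants: 12 6-methylhept-5-en-1-yne; 10 2-(chloromethyl)-1,3-bis(methoxymethoxy)-5-(triisopropylsilyloxy)benzene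
Product: 14 {4-[(2E)-3,7-dimethylocta-2,6-dien-1-yl]-3,5-bis(methoxymethoxy)phenoxy}tri(propan-2-yl)silane, via E-alkenylalane 13 (not isolated)
Conditions: 12 (1.4 eq), Me3Al (2 eq per alkyne), Cp2ZrCl2 (0.25 eq), ClCH2CH2Cl, 0 °C → rt; volatiles and excess Me3Al removed in vacuo; THF; 10 (1.0 eq), NiCl2(PPh3)2 (5 mol %)/n-BuLi (10 mol %), 0 °C → rt
Reagents that add atoms: trimethylaluminium, C[Al](C)C
Why: Cp2ZrCl2/Me3Al adds methyl and aluminium syn across the terminal alkyne with aluminium on C1 (Negishi carboalumination), so alane 13 carries the future C3'' methyl cis to the metal; Ni(0) then inserts into the benzylic C–Cl bond of 10, the alkenyl group transmetalates from aluminium to nickel, and reductive elimination forms C1''–C2'' with retention of alkene geometry, giving the 2E (geranyl, not neryl) chain. The closest known reaction type is the one-pot methylalumination/nickel-catalysed benzylation of alkenylalanes used for the polyprenyl side chains of ubiquinones. No ring is closed and no stereocentre is formed; the selectivity needed is E geometry, and it is fixed by the syn addition and the stereoretentive coupling. Regiochemistry on ring A needs no control, because the chloromethyl carbon was placed between the two MOM ethers in step 4 and the arene is symmetric. Excess Me3Al is stripped and the coupling is run in THF, so the Lewis-basic solvent tempers the alanes and the MOM acetals, the TIPS ether and the labile chloride should survive; the remote trisubstituted alkene of 12 is inert to carbometalation.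

Step 8
Reactants: 14 {4-[(2E)-3,7-dimethylocta-2,6-dien-1-yl]-3,5-bis(methoxymethoxy)phenoxy}tri(propan-2-yl)silane
Product: 15 4-[(2E)-3,7-dimethylocta-2,6-dien-1-yl]-3,5-bis(methoxymethoxy)phenol
Conditions: TBAF (1.1 eq), THF, 0 °C
Reagents that add atoms: none
Why: Fluoride-induced desilylation frees the single phenol, para to the geranyl group, while the MOM acetals and the alkenes are inert.

Step 9
Reactants: 15 4-[(2E)-3,7-dimethylocta-2,6-dien-1-yl]-3,5-bis(methoxymethoxy)phenol
Product: 16 4-[(2E)-3,7-dimethylocta-2,6-dien-1-yl]-2-iodo-3,5-bis(methoxymethoxy)phenol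
Conditions: NIS (1.0 eq), CH2Cl2, −40 → 0 °C, dark
Reagents that add atoms: N-iodosuccinimide, O=C1CCC(=O)N1I
Why: Electrophilic aromatic iodination ortho to the free phenol; the two open ring positions are equivalent and far more nucleophilic than the trisubstituted alkenes, and one equivalent of reagent at low temperature limits di-iodination.

Step 10
Reactants: 16 4-[(2E)-3,7-dimethylocta-2,6-dien-1-yl]-2-iodo-3,5-bis(methoxymethoxy)phenol
Product: 18 1-{3-[(2E)-3,7-dimethylocta-2,6-dien-1-yl]-6-hydroxy-2,4-bis(methoxymethoxy)phenyl}ethan-1-one, via enol ether 17 (not isolated)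
Conditions: tributyl(1-ethoxyvinyl)stannane (1.5 eq), Pd(PPh3)4 (5 mol %), toluene, 100 °C; then 1 M HCl, THF, 0 °C → rt, short contact
Reagents that add atoms: tributyl(1-ethoxyvinyl)stannane, CCCC[Sn](CCCC)(CCCC)C(=C)OCC; water, O
Why: Stille coupling with the 1-ethoxyvinyl stannane as an acetyl equivalent, followed by mild hydrolysis of the enol ether, installs the acetyl group without the Lewis acids of a Friedel–Crafts or Fries reaction, which would cleave the MOM ethers or cyclise the geranyl chain.

Step 11
Reactants: 19 3,5-dihydroxybenzaldehyde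
Product: 20 3,5-bis(methoxymethoxy)benzaldehyde
Conditions: MOMCl (2.5 eq), i-Pr2NEt (3 eq), CH2Cl2, 0 °C → rt
Reagents that add atoms: chloromethyl methyl ether, COCCl
Why: O-alkylation (MOM protection) of both phenols gives a non-enolisable aldehyde carrying the same protecting group as ring A.

Step 12
Reactants: 18 1-{3-[(2E)-3,7-dimethylocta-2,6-dien-1-yl]-6-hydroxy-2,4-bis(methoxymethoxy)phenyl}ethan-1-one; 20 3,5-bis(methoxymethoxy)benzaldehyde
Product: 21 (2E)-3-[3,5-bis(methoxymethoxy)phenyl]-1-{3-[(2E)-3,7-dimethylocta-2,6-dien-1-yl]-6-hydroxy-2,4-bis(methoxymethoxy)phenyl}prop-2-en-1-one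
Conditions: KOH (excess), EtOH, rt; neutralised cold to pH 6–7
Reagents that add atoms: none
Why: Claisen–Schmidt (aldol) condensation of the methyl ketone with the non-enolisable aldehyde gives the E-chalcone, which persists as its phenoxide under the basic conditions; MOM ethers and the geranyl chain are base-stable.

Step 13
Reactants: 21 (2E)-3-[3,5-bis(methoxymethoxy)phenyl]-1-{3-[(2E)-3,7-dimethylocta-2,6-dien-1-yl]-6-hydroxy-2,4-bis(methoxymethoxy)phenyl}prop-2-en-1-one
Product: 22 (2S)-2-[3,5-bis(methoxymethoxy)phenyl]-6-[(2E)-3,7-dimethylocta-2,6-dien-1-yl]-5,7-bis(methoxymethoxy)-2,3-dihydro-4H-chromen-4-one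
Conditions: quinidine-derived bifunctional thiourea [N-3,5-bis(trifluoromethyl)phenyl-N'-(9-deoxy-epi-quinidin-9-yl)thiourea] (10 mol %), PhCl, 25 °C
Reagents that add atoms: none
Why: Organocatalytic asymmetric intramolecular oxa-Michael addition (6-endo-trig), in which the quinuclidine nitrogen activates the only free phenol while the thiourea binds the enone carbonyl, so the oxygen adds to one enantiotopic face of the β-carbon and sets C2 as S; the regiochemistry (6-geranyl, not 8-geranyl) is fixed because the other ortho oxygen is a MOM ether.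

Step 14
Reactants: 22 (2S)-2-[3,5-bis(methoxymethoxy)phenyl]-6-[(2E)-3,7-dimethylocta-2,6-dien-1-yl]-5,7-bis(methoxymethoxy)-2,3-dihydro-4H-chromen-4-one
Product: 23 schizolaenone C, (2S)-2-(3,5-dihydroxyphenyl)-6-[(2E)-3,7-dimethylocta-2,6-dien-1-yl]-5,7-dihydroxy-2,3-dihydro-4H-chromen-4-one
Conditions: 3 M aq HCl/MeOH (1:5), rt → 40 °C, monitored; NaHCO3 quench
Reagents that add atoms: none
Why: Acid-catalysed acetal methanolysis removes all four MOM groups, and dilute acid at low temperature should neither cyclise the geranyl chain onto the flanking phenols nor open the flavanone ring, so C2 stays S.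

**Compound list**

1 | resorcinol | Oc1cccc(O)c1 | starting material
2 | 1,3-bis(methoxymethoxy)benzene | COCOc1cccc(OCOC)c1 | intermediate
3 | 2-[3,5-bis(methoxymethoxy)phenyl]-4,4,5,5-tetramethyl-1,3,2-dioxaborolane | COCOc1cc(OCOC)cc(c1)B1OC(C)(C)C(C)(C)O1 | intermediate
4 | 3,5-bis(methoxymethoxy)phenol | COCOc1cc(O)cc(OCOC)c1 | intermediate
5 | [3,5-bis(methoxymethoxy)phenoxy]tri(propan-2-yl)silane | COCOc1cc(OCOC)cc(O[Si](C(C)C)(C(C)C)C(C)C)c1 | intermediate
6 | [2,6-bis(methoxymethoxy)-4-(triisopropylsilyloxy)phenyl]lithium | [Li]c1c(OCOC)cc(O[Si](C(C)C)(C(C)C)C(C)C)cc1OCOC | intermediate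
7 | 2,6-bis(methoxymethoxy)-4-(triisopropylsilyloxy)benzaldehyde | O=Cc1c(OCOC)cc(O[Si](C(C)C)(C(C)C)C(C)C)cc1OCOC | intermediate
8 | [2,6-bis(methoxymethoxy)-4-(triisopropylsilyloxy)phenyl]methanol | OCc1c(OCOC)cc(O[Si](C(C)C)(C(C)C)C(C)C)cc1OCOC | intermediate
9 | [2,6-bis(methoxymethoxy)-4-(triisopropylsilyloxy)phenyl]methyl methanesulfonate | CS(=O)(=O)OCc1c(OCOC)cc(O[Si](C(C)C)(C(C)C)C(C)C)cc1OCOC | intermediate
10 | 2-(chloromethyl)-1,3-bis(methoxymethoxy)-5-(triisopropylsilyloxy)benzene | ClCc1c(OCOC)cc(O[Si](C(C)C)(C(C)C)C(C)C)cc1OCOC | intermediate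
11 | 5-bromo-2-methylpent-2-ene | CC(C)=CCCBr | starting material
12 | 6-methylhept-5-en-1-yne | C#CCCC=C(C)C | intermediate
13 | [(1E)-2,6-dimethylhepta-1,5-dien-1-yl]dimethylalumane | CC(C)=CCC/C(C)=C/[Al](C)C | intermediate
14 | {4-[(2E)-3,7-dimethylocta-2,6-dien-1-yl]-3,5-bis(methoxymethoxy)phenoxy}tri(propan-2-yl)silane | CC(C)=CCC/C(C)=C/Cc1c(OCOC)cc(O[Si](C(C)C)(C(C)C)C(C)C)cc1OCOC | intermediate
15 | 4-[(2E)-3,7-dimethylocta-2,6-dien-1-yl]-3,5-bis(methoxymethoxy)phenol | CC(C)=CCC/C(C)=C/Cc1c(OCOC)cc(O)cc1OCOC | intermediate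
16 | 4-[(2E)-3,7-dimethylocta-2,6-dien-1-yl]-2-iodo-3,5-bis(methoxymethoxy)phenol | CC(C)=CCC/C(C)=C/Cc1c(OCOC)cc(O)c(I)c1OCOC | intermediate
17 | 4-[(2E)-3,7-dimethylocta-2,6-dien-1-yl]-2-(1-ethoxyethenyl)-3,5-bis(methoxymethoxy)phenol | CC(C)=CCC/C(C)=C/Cc1c(OCOC)cc(O)c(C(=C)OCC)c1OCOC | intermediate
18 | 1-{3-[(2E)-3,7-dimethylocta-2,6-dien-1-yl]-6-hydroxy-2,4-bis(methoxymethoxy)phenyl}ethan-1-one | CC(C)=CCC/C(C)=C/Cc1c(OCOC)cc(O)c(C(C)=O)c1OCOC | intermediate
19 | 3,5-dihydroxybenzaldehyde | O=Cc1cc(O)cc(O)c1 | starting material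
20 | 3,5-bis(methoxymethoxy)benzaldehyde | O=Cc1cc(OCOC)cc(OCOC)c1 | intermediate
21 | (2E)-3-[3,5-bis(methoxymethoxy)phenyl]-1-{3-[(2E)-3,7-dimethylocta-2,6-dien-1-yl]-6-hydroxy-2,4-bis(methoxymethoxy)phenyl}prop-2-en-1-one | CC(C)=CCC/C(C)=C/Cc1c(OCOC)cc(O)c(C(=O)/C=C/c2cc(OCOC)cc(OCOC)c2)c1OCOC | intermediate
22 | (2S)-2-[3,5-bis(methoxymethoxy)phenyl]-6-[(2E)-3,7-dimethylocta-2,6-dien-1-yl]-5,7-bis(methoxymethoxy)-2,3-dihydro-4H-chromen-4-one | CC(C)=CCC/C(C)=C/Cc1c(OCOC)cc2c(c1OCOC)C(=O)C[C@@H](c1cc(OCOC)cc(OCOC)c1)O2 | intermediate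
23 | schizolaenone C, (2S)-2-(3,5-dihydroxyphenyl)-6-[(2E)-3,7-dimethylocta-2,6-dien-1-yl]-5,7-dihydroxy-2,3-dihydro-4H-chromen-4-one | CC(C)=CCC/C(C)=C/Cc1c(O)cc2c(c1O)C(=O)C[C@@H](c1cc(O)cc(O)c1)O2 | target

**Step count**

Total step count: 14. Longest linear sequence: 12 steps (steps 1–5, 7–10, 12–14).

**Steps most likely to fail, with fallbacks**

Step 13, enantioselective ring closure. The catalyst may discriminate poorly between the two faces of the enone, and enantiomeric purity may erode through reversible ring opening under the basic catalyst. The fallback sets out from chalcone 21 and gives up catalyst control of the closure. Cyclisation with NaOAc in refluxing EtOH should give the racemic tetra-MOM flavanone F1. Kinetic resolution by Noyori-type asymmetric transfer hydrogenation (RuCl(p-cymene)(TsDPEN), HCO2H/Et3N, the catalyst antipode that reduces the 2R ketone) should then convert the 2R enantiomer into the (2R,4R)-cis-flavan-4-ol F2 and leave the 2S ketone. After chromatographic separation the route is rejoined at 22.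

Step 7, the key coupling. The electron-rich benzylic chloride may ionise and self-alkylate, or residual methylalanes may cleave the MOM acetals, before nickel engages the C–Cl bond. Incomplete regiocontrol in the carboalumination would also carry a 1,1-disubstituted alkene isomer into the product. The fallback sets out from silyl ether 5 and reverses the polarity of the benzylic bond formation. Lithiation as in step 4 gives aryllithium 6, and copper-catalysed allylic substitution with commercial (E)-geranyl bromide (CuBr·SMe2 10 mol %, THF, −78 °C → rt) should give 14 directly. The alkene geometry is then taken from the reagent, and the route is rejoined at 14.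

Step 10, acetyl installation. Oxidative addition into the doubly ortho-substituted, electron-rich C–I bond may be slow, so protodeiodination may compete, and the acidic hydrolysis of the enol ether may start to remove the MOM group next to the new ketone. The fallback sets out from phenol 15 and bypasses iodide 16. Magnesium-mediated ortho-formylation (MgCl2, Et3N, paraformaldehyde, MeCN, reflux) should give the salicylaldehyde F3. Addition of MeMgBr (3 eq, THF, 0 °C) gives the secondary benzylic alcohol F4, which is oxidised without storage (activated MnO2, CH2Cl2, rt) to acetophenone 18, where the route is rejoined.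

**Further compounds**

F1 | step 13 | rac-2-[3,5-bis(methoxymethoxy)phenyl]-6-[(2E)-3,7-dimethylocta-2,6-dien-1-yl]-5,7-bis(methoxymethoxy)-2,3-dihydro-4H-chromen-4-one | CC(C)=CCC/C(C)=C/Cc1c(OCOC)cc2c(c1OCOC)C(=O)CC(c1cc(OCOC)cc(OCOC)c1)O2
F2 | step 13 | (2R,4R)-2-[3,5-bis(methoxymethoxy)phenyl]-6-[(2E)-3,7-dimethylocta-2,6-dien-1-yl]-5,7-bis(methoxymethoxy)-3,4-dihydro-2H-chromen-4-ol | CC(C)=CCC/C(C)=C/Cc1c(OCOC)cc2c(c1OCOC)[C@H](O)C[C@H](c1cc(OCOC)cc(OCOC)c1)O2
F0 | step 7 | none | none
F3 | step 10 | 3-[(2E)-3,7-dimethylocta-2,6-dien-1-yl]-6-hydroxy-2,4-bis(methoxymethoxy)benzaldehyde | CC(C)=CCC/C(C)=C/Cc1c(OCOC)cc(O)c(C=O)c1OCOC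
F4 | step 10 | rac-4-[(2E)-3,7-dimethylocta-2,6-dien-1-yl]-2-(1-hydroxyethyl)-3,5-bis(methoxymethoxy)phenol | CC(C)=CCC/C(C)=C/Cc1c(OCOC)cc(O)c(C(C)O)c1OCOC
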